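**Retrosynthesis**
1. Kuwanon E ⇒ C5′ geranyl installed by Stille coupling of a 5′-bromide ⇒ 5′-Br, 2′-OH flavanone, silyl-protected.
2. The 2′-OH comes from photoredox ipso-hydroxylation of a 2′-Bpin ⇒ sterically directed Ir-catalysed C2′–H borylation of 7,4′-bis-TIPS-(2S)-naringenin.
3. All three rings and the only stereocentre (C2, S) are already in (2S)-naringenin. No ring is formed, and C2 is never touched. Every step is non-basic or only weakly basic, at rt or mild heat.

Assumption: (2S)-naringenin is available as the single natural enantiomer, bought directly or obtained from naringin. The sequence is meant to leave C2 unchanged, but stereochemical retention under the amine and fluoride steps has not been confirmed.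

**Step 1**
Reactants: 1 (2S)-naringenin; 2 TIPSCl
Product: 3 (2S)-7,4′-bis-O-TIPS-naringenin
Conditions: 2 (2.3 equiv), imidazole, DMF, 25 °C
Reagents that add atoms: TIPSCl, CC(C)[Si](Cl)(C(C)C)C(C)C
Why: Silylation of the two free phenols (7-OH and 4′-OH). The 5-OH is locked by hydrogen bonding to C4=O and stays free. No stereocentre is formed, and C2 is untouched under these mild conditions.

**Step 2**
Reactants: 3; 4 B2pin2
Product: 5 (2S)-2′-Bpin-7,4′-bis-O-TIPS-naringenin
Conditions: [Ir(OMe)(cod)]2 (1.5 mol%), dtbpy (3 mol%), 4 (1.5 equiv), THF, 80 °C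
Reagents that add atoms: B2pin2, CC1(C)OB(OC1(C)C)B1OC(C)(C)C(C)(C)O1
Why: Proposed new method: sterically governed Ir-catalysed C–H borylation, with C2′ as the only accessible C–H bond.
- A-ring C6–H and C8–H are each flanked by two oxygen substituents (5-OH/7-OTIPS and 7-OTIPS/O1).
- The three isopropyl groups of the 4′-OTIPS shield C3′–H and C5′–H.
- The 2-chromanyl group places its own C2–H in the arene plane, which leaves C2′–H open to the catalyst.
- The closest known reaction is steric-controlled borylation of 1,4-disubstituted arenes, which normally goes ortho to the smaller substituent. It has not been shown on a 2-aryl-chromanone with a bulky silyl ether.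
- The conditions are neutral, so C2 is not epimerised.

**Step 3**
Reactants: 5; 6 O2
Product: 7 (2S)-2′-hydroxy-7,4′-bis-O-TIPS-naringenin
Conditions: Ru(bpy)3Cl2 (1 mol%), iPr2NEt (3 equiv), air, MeCN/H2O 4:1, blue LEDs, 25 °C
Reagents that add atoms: O2, O=O
Why: Visible-light photoredox ipso-hydroxylation of an arylboronate. Superoxide adds to boron, a 1,2-aryl shift follows, and hydrolysis gives the phenol, which forms the C2′–O bond. No stereocentre is formed. The geranyl alkene is not yet present, so it cannot be attacked by singlet oxygen.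

**Step 4**
Reactants: 7; 8 NBS
Product: 9 (2S)-5′-bromo-2′-hydroxy-7,4′-bis-O-TIPS-naringenin
Conditions: 8 (1.0 equiv), CH2Cl2, −40 → 0 °C
Reagents that add atoms: NBS, O=C1CCC(=O)N1Br
Why: Electrophilic aromatic bromination. C5′ is para to the free 2′-OH and is the only strongly activated, unhindered B-ring site. C3′ is hindered by OTIPS and the 2′-OH, and A-ring C6/C8 are hindered and deactivated. C2 is not involved.

**Step 5**
Reactants: 9; 10 (E)-geranyltributylstannane
Product: 11 (2S)-5′-geranyl-2′-hydroxy-7,4′-bis-O-TIPS-naringenin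
Conditions: Pd(PPh3)4 (5 mol%), CuI (10 mol%), DMF, 60 °C
Reagents that add atoms: (E)-geranyltributylstannane, CC(C)=CCC/C(C)=C/C[Sn](CCCC)(CCCC)CCCC
Why: Stille cross-coupling. The allylstannane couples at the α-carbon, which keeps the linear (E)-geranyl chain. The organotin reagent leaves the C4 ketone alone. C2 is not involved.

**Step 6**
Reactants: 11
Product: 12 Kuwanon E, (2S)-5,7,2′,4′-tetrahydroxy-5′-geranylflavanone
Conditions: Et3N·3HF, THF, 0 → 25 °C, short reaction time
Reagents that add atoms: none
Why: Fluoride removal of both aryl TIPS ethers under buffered, near-neutral conditions. The trisubstituted alkene and C2 survive. The final structure is checked against the target SMILES: 5,7-OH A ring, C4 ketone, 2′,4′-diOH, 5′-(E)-geranyl, and a single (2S) centre.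

**Compound list**
1 | (2S)-naringenin | Oc1ccc([C@@H]2CC(=O)c3c(O)cc(O)cc3O2)cc1 | starting material
2 | triisopropylsilyl chloride | CC(C)[Si](Cl)(C(C)C)C(C)C | starting material (reagent)
3 | (2S)-7,4′-bis-O-TIPS-naringenin | CC(C)[Si](C(C)C)(C(C)C)Oc1ccc([C@@H]2CC(=O)c3c(O)cc(O[Si](C(C)C)(C(C)C)C(C)C)cc3O2)cc1 | intermediate
4 | bis(pinacolato)diboron | CC1(C)OB(OC1(C)C)B1OC(C)(C)C(C)(C)O1 | starting material (reagent)
5 | (2S)-2′-Bpin-7,4′-bis-O-TIPS-naringenin | CC(C)[Si](C(C)C)(C(C)C)Oc1ccc([C@@H]2CC(=O)c3c(O)cc(O[Si](C(C)C)(C(C)C)C(C)C)cc3O2)c(B2OC(C)(C)C(C)(C)O2)c1 | intermediate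
6 | dioxygen | O=O | starting material (reagent)
7 | (2S)-2′-hydroxy-7,4′-bis-O-TIPS-naringenin | CC(C)[Si](C(C)C)(C(C)C)Oc1ccc([C@@H]2CC(=O)c3c(O)cc(O[Si](C(C)C)(C(C)C)C(C)C)cc3O2)c(O)c1 | intermediate
8 | N-bromosuccinimide | O=C1CCC(=O)N1Br | starting material (reagent)
9 | (2S)-5′-bromo-2′-hydroxy-7,4′-bis-O-TIPS-naringenin | CC(C)[Si](C(C)C)(C(C)C)Oc1cc(O)c([C@@H]2CC(=O)c3c(O)cc(O[Si](C(C)C)(C(C)C)C(C)C)cc3O2)cc1Br | intermediate
10 | (E)-geranyltributylstannane | CC(C)=CCC/C(C)=C/C[Sn](CCCC)(CCCC)CCCC | starting material (reagent)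
11 | (2S)-5′-geranyl-2′-hydroxy-7,4′-bis-O-TIPS-naringenin | CC(C)=CCC/C(C)=C/Cc1cc([C@@H]2CC(=O)c3c(O)cc(O[Si](C(C)C)(C(C)C)C(C)C)cc3O2)c(O)cc1O[Si](C(C)C)(C(C)C)C(C)C | intermediate
12 | Kuwanon E | CC(C)=CCC/C(C)=C/Cc1cc([C@@H]2CC(=O)c3c(O)cc(O)cc3O2)c(O)cc1O | target

**Totals:** 6 steps; longest linear sequence 6 steps.

**Three steps most likely to fail**
1. **Step 2 (the proposed new step).** The C2′ borylation may be unselective or sluggish, because all four B-ring C–H bonds are ortho to a substituent and C3′ may compete.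
   - Fallback (known chemistry, different approach): build the flavanone B-ring-first. Use Claisen–Schmidt condensation of a protected 2′-hydroxy-4′,6′-dioxyacetophenone with a 2,4-bis-protected 5-geranylbenzaldehyde, then oxa-Michael cyclisation. Isolate the (2S) enantiomer by preparative chiral-phase HPLC.
2. **Step 3.** Over-oxidation of the electron-rich product by singlet oxygen or the excited photocatalyst, or partial C2 epimerisation by iPr2NEt.
   - Fallback: polar oxidation of the C–B bond with NaBO3·4H2O in THF/H2O. This is a peroxide 1,2-aryl shift with no photocatalyst and no amine base.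
3. **Step 5.** The hindered aryl bromide (ortho-OTIPS, free phenols) may couple poorly, or give α/γ or E/Z mixtures.
   - Fallback: skip bromination and stannane, and geranylate compound 7 directly at C5′ (para to the free 2′-OH) by Friedel–Crafts alkylation with geraniol under mild Lewis-acid catalysis.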